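The route rests on cutting the aryl ether bond O1–C8a of the dihydropyranone ring. Because O1 joins the C2 stereocentre to the aromatic carbon C8a of ring A, a pre-set (S)-carbinol at C2 can be coupled to a bromide at C8a. One copper-catalysed intramolecular O-arylation closes the pyran ring with C2 untouched, while C4 is kept as an alcohol so that neither retro-aldol nor chalcone formation is possible. The precursor is the anti (1S,3S)-1,3-diaryl-propane-1,3-diol 17 carrying the C8a bromide and the Z side chain; its phenols are masked as base-tolerant TIPS ethers and the allylic alcohol as a TBS ether. Oxidation at C4 and buffered fluoride then give the target.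

Key step: step 10

Remark on the chemistry: atoms are numbered as in the flavanone (O1, C2, C3, C4, C4a, C5–C8, C8a); diketone 16 is drawn as the diketo tautomer although it should be largely enolised; the C4 configuration is of no consequence for the target because that carbinol is oxidised in step 11; the phenols carry triisopropylsilyl groups because tert-butyldimethylsilyl aryl ethers would be at risk under hot carbonate and in the acylation chemistry.

Step 1
Reactants: 1 3-bromo-2-methylphenol
Product: 3 1-(2-bromo-4-hydroxy-3-methylphenyl)ethanone, via 3-bromo-2-methylphenyl acetate 2 (not isolated)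
Conditions: AcCl (1.2 equiv), TfOH (neat), 0 °C → rt
Reagents that add atoms: acetyl chloride, CC(=O)Cl
Why: O-acylation followed by a triflic-acid-promoted Fries rearrangement (Friedel–Crafts acylation) should place the acetyl group para to the hydroxyl, the electronically preferred site under non-chelating Brønsted-acid conditions, the neighbouring bromine being only a modest steric penalty.

Step 2
Reactants: 3 1-(2-bromo-4-hydroxy-3-methylphenyl)ethanone
Product: 4 1-[2-bromo-3-methyl-4-(triisopropylsilyloxy)phenyl]ethanone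
Conditions: TIPSCl, imidazole, DMF, rt
Reagents that add atoms: triisopropylsilyl chloride, CC(C)[Si](Cl)(C(C)C)C(C)C
Why: Imidazole-promoted silylation of the phenol (silyl ether protection) should give a hindered aryl TIPS ether that withstands the radical, organozinc, enolisation and carbonate conditions ahead.

Step 3
Reactants: 4 1-[2-bromo-3-methyl-4-(triisopropylsilyloxy)phenyl]ethanone
Product: 5 1-[2-bromo-3-(bromomethyl)-4-(triisopropylsilyloxy)phenyl]ethanone
Conditions: NBS (1.05 equiv), AIBN (5 mol %), PhCF3, 80 °C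
Reagents that add atoms: N-bromosuccinimide, O=C1CCC(=O)N1Br
Why: Wohl–Ziegler radical bromination should select the ring methyl (stabilised benzylic radical) over the acetyl methyl, while the non-polar medium and the deactivating acetyl group hold back ionic ring bromination.

Step 4
Reactants: 6 propargyl alcohol
Product: 8 (Z)-3-iodo-2-methylprop-2-en-1-ol, via cyclic vinylmagnesium alkoxide 7 (not isolated)
Conditions: MeMgBr (2.5 equiv), CuI (10 mol %), THF, −10 °C → rt; then I2, THF, −78 → 0 °C
Reagents that add atoms: methylmagnesium bromide, C[Mg]Br; iodine, II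
Why: Copper-catalysed anti-carbomagnesiation of the propargylic alkoxide delivers methyl to C2 and magnesium to C3 within a five-membered chelate, and iodinolysis of the vinyl–magnesium bond with retention fixes the Z geometry (iodine cis to CH2OH).

Step 5
Reactants: 8 (Z)-3-iodo-2-methylprop-2-en-1-ol
Product: 9 (Z)-tert-butyl[(3-iodo-2-methylprop-2-en-1-yl)oxy]dimethylsilane
Conditions: TBSCl, imidazole, CH2Cl2, 0 °C → rt
Reagents that add atoms: tert-butyldimethylsilyl chloride, CC(C)(C)[Si](C)(C)Cl
Why: Standard silylation of the primary allylic alcohol (silyl ether protection) removes the acidic proton before the organozinc coupling and leaves the vinyl iodide geometry untouched.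

Step 6
Reactants: 5 1-[2-bromo-3-(bromomethyl)-4-(triisopropylsilyloxy)phenyl]ethanone; 9 (Z)-tert-butyl[(3-iodo-2-methylprop-2-en-1-yl)oxy]dimethylsilane
Product: 11 1-[2-bromo-3-[(Z)-4-(tert-butyldimethylsilyloxy)-3-methylbut-2-enyl]-4-(triisopropylsilyloxy)phenyl]ethanone, via benzylic zinc bromide 10 (not isolated)
Conditions: Zn dust (activated), LiCl, THF, 0 °C → rt; then 9, Pd(PPh3)4 (5 mol %), THF, rt
Reagents that add atoms: none
Why: LiCl-assisted zinc insertion into the benzylic C–Br bond tolerates the ketone and the aryl bromide, and the Negishi coupling should proceed with retention of alkene geometry because Pd(0)/PPh3 at room temperature inserts into the vinyl C–I bond far faster than into the di-ortho-substituted aryl C–Br bond.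

Step 7
Reactants: 12 3,4-dihydroxybenzoic acid
Product: 14 3,4-bis(triisopropylsilyloxy)benzoic acid, via triisopropylsilyl ester 13 (not isolated)
Conditions: TIPSCl (3.3 equiv), imidazole, DMF, rt → 40 °C; then K2CO3, THF/H2O, rt; aq. citric acid work-up
Reagents that add atoms: triisopropylsilyl chloride, CC(C)[Si](Cl)(C(C)C)C(C)C
Why: Exhaustive silylation followed by selective hydrolysis of the far more labile silyl ester (silyl protection, silyl ester cleavage) should free the acid while both hindered aryl TIPS ethers stay in place.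

Step 8
Reactants: 14 3,4-bis(triisopropylsilyloxy)benzoic acid; 11 1-[2-bromo-3-[(Z)-4-(tert-butyldimethylsilyloxy)-3-methylbut-2-enyl]-4-(triisopropylsilyloxy)phenyl]ethanone
Product: 16 1-[3,4-bis(triisopropylsilyloxy)phenyl]-3-[2-bromo-3-[(Z)-4-(tert-butyldimethylsilyloxy)-3-methylbut-2-enyl]-4-(triisopropylsilyloxy)phenyl]propane-1,3-dione, via acid chloride 15 (not isolated)
Conditions: (COCl)2, DMF (cat.), CH2Cl2, 0 °C → rt, evaporate; then 11, MgBr2·OEt2, i-Pr2NEt, CH2Cl2, rt
Reagents that add atoms: none
Why: Magnesium-mediated soft enolisation of the methyl ketone and C-acylation by the aroyl chloride (crossed Claisen-type acylation) should form the 1,3-diketone without strong base or alkoxide by-products, so the aryl silyl ethers are not attacked and the chelated magnesium diketonate resists over-acylation.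

Step 9
Reactants: 16 1-[3,4-bis(triisopropylsilyloxy)phenyl]-3-[2-bromo-3-[(Z)-4-(tert-butyldimethylsilyloxy)-3-methylbut-2-enyl]-4-(triisopropylsilyloxy)phenyl]propane-1,3-dione
Product: 17 (1S,3S)-1-[3,4-bis(triisopropylsilyloxy)phenyl]-3-[2-bromo-3-[(Z)-4-(tert-butyldimethylsilyloxy)-3-methylbut-2-enyl]-4-(triisopropylsilyloxy)phenyl]propane-1,3-diol
Conditions: RuCl[(S,S)-TsDPEN](p-cymene) (3 mol %), HCO2H/Et3N (5:2), CH2Cl2, 35 °C
Reagents that add atoms: none
Why: Noyori–Ikariya asymmetric transfer hydrogenation should reduce both aryl ketones under catalyst control (the (S,S)-catalyst gives (S)-carbinols from aryl ketones, and both centres rank O > aryl > CH2 > H), giving the anti (1S,3S)-diol while the alkene and the aryl bromide are not touched.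

Step 10
Reactants: 17 (1S,3S)-1-[3,4-bis(triisopropylsilyloxy)phenyl]-3-[2-bromo-3-[(Z)-4-(tert-butyldimethylsilyloxy)-3-methylbut-2-enyl]-4-(triisopropylsilyloxy)phenyl]propane-1,3-diol
Product: 18 (2S,4S)-2-[3,4-bis(triisopropylsilyloxy)phenyl]-8-[(Z)-4-(tert-butyldimethylsilyloxy)-3-methylbut-2-enyl]-7-(triisopropylsilyloxy)chroman-4-ol
Conditions: CuI (20 mol %), 3,4,7,8-tetramethyl-1,10-phenanthroline (40 mol %), Cs2CO3 (2 equiv), 4 Å MS, degassed toluene (0.02 M), 100 °C
Reagents that add atoms: none
Why: Ullmann-type C–O coupling: carbonate generates a ligated Cu(I) alkoxide of the C2 hydroxyl, which adds oxidatively to the C8a–Br bond and reductively eliminates the O1–C8a bond in a Cu(I)/Cu(III) cycle. The closest known reaction is the copper-catalysed intramolecular O-arylation of 1-aryl-3-(2-bromoaryl)propan-1-ols to 2-arylchromans. The dihydropyran ring closes in a 6-exo sense at the sp2 carbon C8a (the departing bromide lies outside the new ring) through a seven-membered aryl–copper alkoxide chelate. No stereocentre is created, and since neither the C2–O nor the C4–O bond is broken, both carbinols keep their S configuration. The step needs C2–OH over C4–OH selectivity and ring closure over intermolecular coupling: the C4 alkoxide could only give a four-membered benzoxete, so its copper chelate is a reversible dead end, and high dilution suppresses dimerisation. With no carbonyl in the substrate there is no retro-aldol or E1cB exit, and the hindered aryl TIPS ethers are chosen to survive hot carbonate in toluene.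

Step 11
Reactants: 18 (2S,4S)-2-[3,4-bis(triisopropylsilyloxy)phenyl]-8-[(Z)-4-(tert-butyldimethylsilyloxy)-3-methylbut-2-enyl]-7-(triisopropylsilyloxy)chroman-4-ol
Product: 19 (S)-2-[3,4-bis(triisopropylsilyloxy)phenyl]-8-[(Z)-4-(tert-butyldimethylsilyloxy)-3-methylbut-2-enyl]-7-(triisopropylsilyloxy)chroman-4-one
Conditions: Dess–Martin periodinane, pyridine, CH2Cl2, 0 °C → rt
Reagents that add atoms: none
Why: Dess–Martin oxidation should convert the only free hydroxyl, the benzylic C4 carbinol, into the ketone under buffered non-basic conditions that neither open the new flavanone ring nor epimerise C2.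

Step 12
Reactants: 19 (S)-2-[3,4-bis(triisopropylsilyloxy)phenyl]-8-[(Z)-4-(tert-butyldimethylsilyloxy)-3-methylbut-2-enyl]-7-(triisopropylsilyloxy)chroman-4-one
Product: 20 (S)-2-(3,4-dihydroxyphenyl)-7-hydroxy-8-[(Z)-4-hydroxy-3-methylbut-2-enyl]chroman-4-one
Conditions: TBAF/AcOH (1:1, 6 equiv), degassed THF, 0 °C → rt
Reagents that add atoms: none
Why: Fluoride-induced desilylation buffered with acetic acid should remove the three aryl TIPS ethers and the allylic TBS ether in one operation without the basic conditions that would racemise C2 through retro-oxa-Michael ring opening.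

Compound list
1 | 3-bromo-2-methylphenol | Cc1c(O)cccc1Br | starting material
2 | 3-bromo-2-methylphenyl acetate | CC(=O)Oc1cccc(Br)c1C | intermediate
3 | 1-(2-bromo-4-hydroxy-3-methylphenyl)ethanone | CC(=O)c1ccc(O)c(C)c1Br | intermediate
4 | 1-[2-bromo-3-methyl-4-(triisopropylsilyloxy)phenyl]ethanone | CC(=O)c1ccc(O[Si](C(C)C)(C(C)C)C(C)C)c(C)c1Br | intermediate
5 | 1-[2-bromo-3-(bromomethyl)-4-(triisopropylsilyloxy)phenyl]ethanone | CC(=O)c1ccc(O[Si](C(C)C)(C(C)C)C(C)C)c(CBr)c1Br | intermediate
6 | propargyl alcohol (prop-2-yn-1-ol) | C#CCO | starting material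
7 | 4-methyl-2,5-dihydro-1,2-oxamagnesole (cyclic vinylmagnesium alkoxide, Mg cis to CH2O) | CC1=C[Mg]OC1 | intermediate
8 | (Z)-3-iodo-2-methylprop-2-en-1-ol | C/C(=C/I)CO | intermediate
9 | (Z)-tert-butyl[(3-iodo-2-methylprop-2-en-1-yl)oxy]dimethylsilane | C/C(=C/I)CO[Si](C)(C)C(C)(C)C | intermediate
10 | [3-acetyl-2-bromo-6-(triisopropylsilyloxy)benzyl]zinc bromide | CC(=O)c1ccc(O[Si](C(C)C)(C(C)C)C(C)C)c(C[Zn]Br)c1Br | intermediate
11 | 1-[2-bromo-3-[(Z)-4-(tert-butyldimethylsilyloxy)-3-methylbut-2-enyl]-4-(triisopropylsilyloxy)phenyl]ethanone | CC(=O)c1ccc(O[Si](C(C)C)(C(C)C)C(C)C)c(C/C=C(/C)CO[Si](C)(C)C(C)(C)C)c1Br | intermediate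
12 | 3,4-dihydroxybenzoic acid | O=C(O)c1ccc(O)c(O)c1 | starting material
13 | triisopropylsilyl 3,4-bis(triisopropylsilyloxy)benzoate | CC(C)[Si](OC(=O)c1ccc(O[Si](C(C)C)(C(C)C)C(C)C)c(O[Si](C(C)C)(C(C)C)C(C)C)c1)(C(C)C)C(C)C | intermediate
14 | 3,4-bis(triisopropylsilyloxy)benzoic acid | O=C(O)c1ccc(O[Si](C(C)C)(C(C)C)C(C)C)c(O[Si](C(C)C)(C(C)C)C(C)C)c1 | intermediate
15 | 3,4-bis(triisopropylsilyloxy)benzoyl chloride | O=C(Cl)c1ccc(O[Si](C(C)C)(C(C)C)C(C)C)c(O[Si](C(C)C)(C(C)C)C(C)C)c1 | intermediate
16 | 1-[3,4-bis(triisopropylsilyloxy)phenyl]-3-[2-bromo-3-[(Z)-4-(tert-butyldimethylsilyloxy)-3-methylbut-2-enyl]-4-(triisopropylsilyloxy)phenyl]propane-1,3-dione | O=C(CC(=O)c1ccc(O[Si](C(C)C)(C(C)C)C(C)C)c(C/C=C(/C)CO[Si](C)(C)C(C)(C)C)c1Br)c1ccc(O[Si](C(C)C)(C(C)C)C(C)C)c(O[Si](C(C)C)(C(C)C)C(C)C)c1 | intermediate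
17 | (1S,3S)-1-[3,4-bis(triisopropylsilyloxy)phenyl]-3-[2-bromo-3-[(Z)-4-(tert-butyldimethylsilyloxy)-3-methylbut-2-enyl]-4-(triisopropylsilyloxy)phenyl]propane-1,3-diol | O[C@H](c1ccc(O[Si](C(C)C)(C(C)C)C(C)C)c(O[Si](C(C)C)(C(C)C)C(C)C)c1)C[C@H](O)c1ccc(O[Si](C(C)C)(C(C)C)C(C)C)c(C/C=C(/C)CO[Si](C)(C)C(C)(C)C)c1Br | intermediate
18 | (2S,4S)-2-[3,4-bis(triisopropylsilyloxy)phenyl]-8-[(Z)-4-(tert-butyldimethylsilyloxy)-3-methylbut-2-enyl]-7-(triisopropylsilyloxy)chroman-4-ol | C/C(=C/Cc1c(O[Si](C(C)C)(C(C)C)C(C)C)ccc2c1O[C@H](c1ccc(O[Si](C(C)C)(C(C)C)C(C)C)c(O[Si](C(C)C)(C(C)C)C(C)C)c1)C[C@@H]2O)CO[Si](C)(C)C(C)(C)C | intermediate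
19 | (S)-2-[3,4-bis(triisopropylsilyloxy)phenyl]-8-[(Z)-4-(tert-butyldimethylsilyloxy)-3-methylbut-2-enyl]-7-(triisopropylsilyloxy)chroman-4-one | C/C(=C/Cc1c(O[Si](C(C)C)(C(C)C)C(C)C)ccc2c1O[C@H](c1ccc(O[Si](C(C)C)(C(C)C)C(C)C)c(O[Si](C(C)C)(C(C)C)C(C)C)c1)CC2=O)CO[Si](C)(C)C(C)(C)C | intermediate
20 | (S)-2-(3,4-dihydroxyphenyl)-7-hydroxy-8-[(Z)-4-hydroxy-3-methylbut-2-enyl]chroman-4-one | C/C(=C/Cc1c(O)ccc2c1O[C@H](c1ccc(O)c(O)c1)CC2=O)CO | target

Total step count: 12. Longest linear sequence: 9 steps (steps 1, 2, 3, 6, 8, 9, 10, 11, 12).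

Steps most likely to fail

Step 10. Oxidative addition of copper into the electron-rich C8a–Br bond, which is flanked by two ortho substituents, may be too slow. Protodebromination or transfer of silyl groups from the aryl ethers to the alkoxides could then take over on prolonged heating. The fallback moves the same ring closure to a palladium(0)/bulky-phosphine manifold, in which oxidative addition precedes alkoxide binding and hindered bromides react at lower temperature with a milder base. It sets out from 17 and returns at 18 directly: Pd(OAc)2 with 2-(di-tert-butylphosphino)-1,1′-binaphthyl, K3PO4, toluene, 70 °C. No new compound arises on this way (F0).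

Step 9. Transfer hydrogenation of the strongly enolised, chelating diketone may stall at the β-hydroxy ketone stage. That electron-rich benzylic aldol may also dehydrate, with loss of material and of anti selectivity. The fallback builds the C2 carbinol by C–C bond formation and bypasses the diketone altogether. It sets out from 11, which is converted with TMSOTf/Et3N in CH2Cl2 into the trimethylsilyl enol ether 1-[2-bromo-3-[(Z)-4-(tert-butyldimethylsilyloxy)-3-methylbut-2-enyl]-4-(triisopropylsilyloxy)phenyl]-1-(trimethylsilyloxy)ethene F2. Its partner, 3,4-bis(triisopropylsilyloxy)benzaldehyde F1, would be made from commercial 3,4-dihydroxybenzaldehyde with TIPSCl/imidazole. A catalytic enantioselective Mukaiyama aldol addition (SiCl4 activated by a chiral bisphosphoramide, i-Pr2NEt, CH2Cl2, −78 °C), with the catalyst antipode that directs attack to the Si face of the aldehyde, should give after aqueous work-up (S)-3-[3,4-bis(triisopropylsilyloxy)phenyl]-1-[2-bromo-3-[(Z)-4-(tert-butyldimethylsilyloxy)-3-methylbut-2-enyl]-4-(triisopropylsilyloxy)phenyl]-3-hydroxypropan-1-one F3. Hydroxyl-directed Evans–Saksena reduction (Me4NBH(OAc)3, MeCN/AcOH, −20 °C) then delivers the anti diol, and the route is rejoined at 17.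

Step 6. Zinc insertion into the hindered benzylic bromide may be accompanied by Wurtz homocoupling. The organozinc may also be consumed by the acetyl group or by slow insertion at the aryl bromide before cross-coupling. The fallback reverses the polarity of the coupling. It sets out from 9, which undergoes iodine–lithium exchange (t-BuLi, 2 equiv, Et2O, −78 °C) to (Z)-[3-(tert-butyldimethylsilyloxy)-2-methylprop-1-en-1-yl]lithium F4. Quenching with Bu3SnCl gives (Z)-tert-butyldimethyl{[2-methyl-3-(tributylstannyl)prop-2-en-1-yl]oxy}silane F5. Stille coupling of F5 with the benzylic bromide 5 (Pd2(dba)3, tri(2-furyl)phosphine, THF, 50 °C) returns to the route at 11. Palladium should insert into the benzylic C–Br bond much faster than into the hindered aryl bromide, and the alkene geometry should be retained.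

Further compounds
F0 | step 10 | none | none
F1 | step 9 | 3,4-bis(triisopropylsilyloxy)benzaldehyde | O=Cc1ccc(O[Si](C(C)C)(C(C)C)C(C)C)c(O[Si](C(C)C)(C(C)C)C(C)C)c1
F2 | step 9 | 1-[2-bromo-3-[(Z)-4-(tert-butyldimethylsilyloxy)-3-methylbut-2-enyl]-4-(triisopropylsilyloxy)phenyl]-1-(trimethylsilyloxy)ethene | C=C(O[Si](C)(C)C)c1ccc(O[Si](C(C)C)(C(C)C)C(C)C)c(C/C=C(/C)CO[Si](C)(C)C(C)(C)C)c1Br
F3 | step 9 | (S)-3-[3,4-bis(triisopropylsilyloxy)phenyl]-1-[2-bromo-3-[(Z)-4-(tert-butyldimethylsilyloxy)-3-methylbut-2-enyl]-4-(triisopropylsilyloxy)phenyl]-3-hydroxypropan-1-one | O[C@H](c1ccc(O[Si](C(C)C)(C(C)C)C(C)C)c(O[Si](C(C)C)(C(C)C)C(C)C)c1)CC(=O)c1ccc(O[Si](C(C)C)(C(C)C)C(C)C)c(C/C=C(/C)CO[Si](C)(C)C(C)(C)C)c1Br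
F4 | step 6 | (Z)-[3-(tert-butyldimethylsilyloxy)-2-methylprop-1-en-1-yl]lithium | C/C(=C/[Li])CO[Si](C)(C)C(C)(C)C
F5 | step 6 | (Z)-tert-butyldimethyl{[2-methyl-3-(tributylstannyl)prop-2-en-1-yl]oxy}silane | C/C(=C/[Sn](CCCC)(CCCC)CCCC)CO[Si](C)(C)C(C)(C)C
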